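**Retrosynthetic overview**
- Feature: C4 of the flavone is a ketone carbon on C4a of ring A, ortho to the C8a–O1 oxygen, so it is the formyl carbon of a salicylaldehyde. C3, C2 and ring B can then be brought in as one aroylmethyl unit (a β-keto sulfoxonium ylide).
- Key disconnection: C4–C3 and O1–C2 of ring C, both made in one flask by Cp*Rh-catalysed formyl C–H functionalisation of a 7-O-silyl salicylaldehyde with a 5'-O-benzyl aroyl sulfoxonium ylide, followed by cyclodehydration.
- Ring A piece: silylation, Baeyer–Villiger oxidation with formate cleavage, MOM protection, directed ortho-lithiation and formylation between OMOM and OMe, MOM removal. Ring B piece: O-benzylation of the phenolic ester, then acyl substitution with dimethylsulfoxonium methylide.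
- Ring order: rings A and B are bought as benzenes; ring C is the only ring formed, in the key step. Desilylation and hydrogenolysis then free the 7- and 5'-hydroxyls.

Key step: step 8

Assumption: the three building blocks marked as starting materials in the compound list are taken as purchasable, and flavone numbering (O1, C2–C4, C4a, C5–C8, C8a, primed ring B) is used throughout.

**Route**

Step 1
Reactants: 1 3-hydroxy-4,5-dimethoxybenzaldehyde
Product: 2 3,4-dimethoxy-5-(triisopropylsilyloxy)benzaldehyde
Conditions: TIPSCl, imidazole, DMF, 25 °C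
Reagents that add atoms: triisopropylsilyl chloride, CC(C)[Si](Cl)(C(C)C)C(C)C
Why: O-silylation of a phenol (nucleophilic substitution at silicon, imidazole as base and silyl-transfer agent) should proceed cleanly and installs a bulky, poorly coordinating group that later steers the lithiation.

Step 2
Reactants: 2 3,4-dimethoxy-5-(triisopropylsilyloxy)benzaldehyde
Product: 4 3,4-dimethoxy-5-(triisopropylsilyloxy)phenol, via aryl formate 3 (not isolated)
Conditions: mCPBA, CH2Cl2, 0 → 25 °C; aq. Na2S2O3/NaHCO3 wash; then Et3N, MeOH, 25 °C
Reagents that add atoms: meta-chloroperoxybenzoic acid, OOC(=O)c1cccc(Cl)c1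
Why: Baeyer–Villiger (Dakin-type) oxidation, in which the electron-rich aryl group bearing a para-methoxy substituent migrates in the Criegee intermediate to give the formate, which mild amine-catalysed methanolysis should cleave without touching the hindered aryl silyl ether.

Step 3
Reactants: 4 3,4-dimethoxy-5-(triisopropylsilyloxy)phenol
Product: 5 1,2-dimethoxy-5-(methoxymethoxy)-3-(triisopropylsilyloxy)benzene
Conditions: MOMCl, iPr2NEt, CH2Cl2, 0 → 25 °C
Reagents that add atoms: chloromethyl methyl ether, COCCl
Why: O-alkylation of the phenol with an α-chloro ether (SN1-like acetal formation) should give the MOM ether, which serves as the directing group for the next step.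

Step 4
Reactants: 5 1,2-dimethoxy-5-(methoxymethoxy)-3-(triisopropylsilyloxy)benzene
Product: 7 2,3-dimethoxy-6-(methoxymethoxy)-4-(triisopropylsilyloxy)benzaldehyde, via aryllithium 6 (not isolated)
Conditions: n-BuLi, TMEDA, THF, −20 → 0 °C; then DMF, −78 → 25 °C; H2O
Reagents that add atoms: N,N-dimethylformamide, CN(C)C=O
Why: Directed ortho-metalation, in which the MOM acetal oxygen and the neighbouring methoxy group cooperate to place lithium on the CH between them while the other ortho CH is shielded by the bulky silyl ether, followed by formylation of the aryllithium with DMF.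

Step 5
Reactants: 7 2,3-dimethoxy-6-(methoxymethoxy)-4-(triisopropylsilyloxy)benzaldehyde
Product: 8 2-hydroxy-5,6-dimethoxy-4-(triisopropylsilyloxy)benzaldehyde
Conditions: 2 M aq. HCl, THF, 50 °C
Reagents that add atoms: none
Why: Acid-catalysed acetal hydrolysis of the MOM ether, assisted by the ortho formyl group, should free the phenol while the acid-stable aryl triisopropylsilyl ether stays in place.

Step 6
Reactants: 9 methyl 3-hydroxy-4,5-dimethoxybenzoate
Product: 10 methyl 3-(benzyloxy)-4,5-dimethoxybenzoate
Conditions: BnBr, K2CO3, DMF, 60 °C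
Reagents that add atoms: benzyl bromide, BrCc1ccccc1
Why: Williamson ether synthesis (SN2 of the phenoxide on benzyl bromide) should be clean and gives a protecting group that tolerates the strongly basic ylide step.

Step 7
Reactants: 10 methyl 3-(benzyloxy)-4,5-dimethoxybenzoate; 11 trimethylsulfoxonium iodide
Product: 13 1-[3-(benzyloxy)-4,5-dimethoxyphenyl]-2-[dimethyl(oxo)-λ6-sulfanylidene]ethan-1-one, via dimethylsulfoxonium methylide 12 (not isolated)
Conditions: 11 (3 equiv), KOtBu (3 equiv), THF, reflux, 2 h; then 10, reflux
Reagents that add atoms: none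
Why: Nucleophilic acyl substitution of the ester by the Corey–Chaykovsky methylide, after which deprotonation of the acylated sulfoxonium salt gives the carbonyl-stabilised ylide, a standard preparation of β-keto sulfoxonium ylides.

Step 8
Reactants: 8 2-hydroxy-5,6-dimethoxy-4-(triisopropylsilyloxy)benzaldehyde; 13 1-[3-(benzyloxy)-4,5-dimethoxyphenyl]-2-[dimethyl(oxo)-λ6-sulfanylidene]ethan-1-one
Product: 15 2-[3-(benzyloxy)-4,5-dimethoxyphenyl]-5,6-dimethoxy-7-(triisopropylsilyloxy)-4H-chromen-4-one, via 1,3-diketone 14 (not isolated)
Conditions: 13 (1.5 equiv), [Cp*RhCl2]2 (2.5 mol %), AgSbF6 (10 mol %), NaOAc (20 mol %), AcOH (1 equiv), ClCH2CH2Cl, 80 °C, N2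
Reagents that add atoms: none
Why: AgSbF6 strips chloride from [Cp*RhCl2]2 to give a cationic Cp*Rh species (trivalent rhodium) that binds the phenoxide of 8, and acetate-assisted deprotonation cleaves the adjacent formyl C–H to a five-membered acyl rhodacycle; ylide 13 then binds through carbon, DMSO leaves to give a rhodium carbene, the acyl group migrates onto the carbene carbon (forming C4–C3) and protonation by AcOH releases the 2-hydroxyaryl 1,3-diketone 14 with the metal returned in its starting oxidation state, so no oxidant is needed. The closest known reaction type is this same Cp*Rh-catalysed aldehyde C–H activation of salicylaldehydes and annulation with sulfoxonium ylides or diazo compounds to chromones. Ring C closes by 6-exo-trig attack of the phenolic oxygen on the ring B carbonyl of 14 followed by loss of water (forming O1–C2), driven by formation of the conjugated 4-pyranone. No stereocenter is formed. The selectivity needed is cleavage of the formyl C–H in preference to aryl C–H bonds, and the ortho hydroxyl secures it because only the aldehyde hydrogen can be reached through a five-membered chelate, while the single aryl C–H of ring A lies between two oxygen substituents and the ylide is used in excess to offset its own slower ortho C–H activation on ring B. The position of the formyl group on ring A, between OH and OMe, was already fixed by the lithiation in step 4.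

Step 9
Reactants: 15 2-[3-(benzyloxy)-4,5-dimethoxyphenyl]-5,6-dimethoxy-7-(triisopropylsilyloxy)-4H-chromen-4-one
Product: 16 2-[3-(benzyloxy)-4,5-dimethoxyphenyl]-7-hydroxy-5,6-dimethoxy-4H-chromen-4-one
Conditions: TBAF, AcOH, THF, 0 °C
Reagents that add atoms: none
Why: Fluoride-mediated desilylation should be fast because the 7-oxygen is a vinylogous carboxylate leaving group, and the acetic acid buffer keeps the medium from becoming basic enough to open the pyranone.

Step 10
Reactants: 16 2-[3-(benzyloxy)-4,5-dimethoxyphenyl]-7-hydroxy-5,6-dimethoxy-4H-chromen-4-one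
Product: 17 7-hydroxy-2-(3-hydroxy-4,5-dimethoxyphenyl)-5,6-dimethoxy-4H-chromen-4-one (7,5'-dihydroxy-5,6,3',4'-tetramethoxyflavone)
Conditions: H2 (1 atm), 10% Pd/C, EtOAc/MeOH, 25 °C
Reagents that add atoms: none
Why: Catalytic hydrogenolysis of the benzyl aryl ether on palladium on carbon (zerovalent palladium) should free the 5'-hydroxyl, while the C2–C3 double bond, conjugated with the carbonyl and both aryl rings, is expected to resist reduction at atmospheric pressure.

**Compound list**

1 | 3-hydroxy-4,5-dimethoxybenzaldehyde | COc1cc(C=O)cc(O)c1OC | starting material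
2 | 3,4-dimethoxy-5-(triisopropylsilyloxy)benzaldehyde | COc1cc(C=O)cc(O[Si](C(C)C)(C(C)C)C(C)C)c1OC | intermediate
3 | 3,4-dimethoxy-5-(triisopropylsilyloxy)phenyl formate | COc1cc(OC=O)cc(O[Si](C(C)C)(C(C)C)C(C)C)c1OC | intermediate (not isolated)
4 | 3,4-dimethoxy-5-(triisopropylsilyloxy)phenol | COc1cc(O)cc(O[Si](C(C)C)(C(C)C)C(C)C)c1OC | intermediate
5 | 1,2-dimethoxy-5-(methoxymethoxy)-3-(triisopropylsilyloxy)benzene | COCOc1cc(OC)c(OC)c(O[Si](C(C)C)(C(C)C)C(C)C)c1 | intermediate
6 | [2,3-dimethoxy-6-(methoxymethoxy)-4-(triisopropylsilyloxy)phenyl]lithium | [Li]c1c(OCOC)cc(O[Si](C(C)C)(C(C)C)C(C)C)c(OC)c1OC | intermediate (not isolated)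
7 | 2,3-dimethoxy-6-(methoxymethoxy)-4-(triisopropylsilyloxy)benzaldehyde | COCOc1cc(O[Si](C(C)C)(C(C)C)C(C)C)c(OC)c(OC)c1C=O | intermediate
8 | 2-hydroxy-5,6-dimethoxy-4-(triisopropylsilyloxy)benzaldehyde | COc1c(O[Si](C(C)C)(C(C)C)C(C)C)cc(O)c(C=O)c1OC | intermediate
9 | methyl 3-hydroxy-4,5-dimethoxybenzoate | COC(=O)c1cc(O)c(OC)c(OC)c1 | starting material
10 | methyl 3-(benzyloxy)-4,5-dimethoxybenzoate | COC(=O)c1cc(OCc2ccccc2)c(OC)c(OC)c1 | intermediate
11 | trimethylsulfoxonium iodide | C[S+](C)(C)=O.[I-] | starting material
12 | dimethylsulfoxonium methylide | C=S(C)(C)=O | intermediate (not isolated)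
13 | 1-[3-(benzyloxy)-4,5-dimethoxyphenyl]-2-[dimethyl(oxo)-λ6-sulfanylidene]ethan-1-one | COc1cc(C(=O)C=S(C)(C)=O)cc(OCc2ccccc2)c1OC | intermediate
14 | 1-[3-(benzyloxy)-4,5-dimethoxyphenyl]-3-[2-hydroxy-5,6-dimethoxy-4-(triisopropylsilyloxy)phenyl]propane-1,3-dione | COc1cc(C(=O)CC(=O)c2c(O)cc(O[Si](C(C)C)(C(C)C)C(C)C)c(OC)c2OC)cc(OCc2ccccc2)c1OC | intermediate (not isolated)
15 | 2-[3-(benzyloxy)-4,5-dimethoxyphenyl]-5,6-dimethoxy-7-(triisopropylsilyloxy)-4H-chromen-4-one | COc1cc(-c2cc(=O)c3c(OC)c(OC)c(O[Si](C(C)C)(C(C)C)C(C)C)cc3o2)cc(OCc2ccccc2)c1OC | intermediate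
16 | 2-[3-(benzyloxy)-4,5-dimethoxyphenyl]-7-hydroxy-5,6-dimethoxy-4H-chromen-4-one | COc1cc(-c2cc(=O)c3c(OC)c(OC)c(O)cc3o2)cc(OCc2ccccc2)c1OC | intermediate
17 | 7-hydroxy-2-(3-hydroxy-4,5-dimethoxyphenyl)-5,6-dimethoxy-4H-chromen-4-one | COc1cc(-c2cc(=O)c3c(OC)c(OC)c(O)cc3o2)cc(O)c1OC | target

**Step count**

Total: 10 steps. Longest linear sequence: 8 steps (steps 1–5, 8, 9, 10); the ring B branch (steps 6 and 7) joins at step 8.

**Steps most likely to fail**

1. Step 8 (key step). Several things may go wrong:
- The formyl group is flanked by OH and OMe, so C–H cleavage may be slow.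
- The acyl rhodium species may lose CO.
- The ylide may be consumed by its own ortho C–H activation and self-annulation on ring B.
- The diketone may not fully cyclodehydrate.
- The silyl ether may be lost early; this would be harmless, since it would give 16 directly.

Fallback (classical Claisen-type diketone route): it sets out from 7 and comes back at 15. Addition of MeMgBr in THF at 0 °C to aldehyde 7 should give 1-[2,3-dimethoxy-6-(methoxymethoxy)-4-(triisopropylsilyloxy)phenyl]ethanol F1 (racemic). Oxidation with Dess–Martin periodinane in CH2Cl2 should give 1-[2,3-dimethoxy-6-(methoxymethoxy)-4-(triisopropylsilyloxy)phenyl]ethanone F2. Its lithium enolate (LiN(SiMe3)2, THF, −78 °C) would be acylated by ester 10 on warming (crossed Claisen condensation) to give 1-[3-(benzyloxy)-4,5-dimethoxyphenyl]-3-[2,3-dimethoxy-6-(methoxymethoxy)-4-(triisopropylsilyloxy)phenyl]propane-1,3-dione F3. Treatment with 2 M aq. HCl in THF at 50 °C (then catalytic TsOH in toluene at 80 °C if needed) would remove the MOM group to give diketone 14, which cyclodehydrates to 15.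

2. Step 4. Lithiation may occur in part at the CH next to the silyl ether, or butyllithium may attack silicon or trigger silyl migration, giving the wrong regioisomer or desilylated material. Fallback (electrophilic ortho-formylation of the free phenol instead of metalation): it sets out from 4 and comes back at 8. Heating phenol 4 with MgCl2, Et3N and paraformaldehyde in MeCN should deliver formaldehyde within the magnesium phenoxide chelate to the less hindered ortho position and give 8 directly, which also skips steps 3 and 5. The bulk of the silyl ether is then the only positional control, so a regioisomer may have to be separated. No compound outside the main route is made on this path (F0).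

3. Step 7. Acyl substitution at the electron-rich, poorly electrophilic ester may stall, leaving ester or giving hydrolysis products. Fallback (acid chloride as acyl donor instead of the ester): it sets out from 10 and comes back at 13. Saponification with LiOH in THF/H2O should give 3-(benzyloxy)-4,5-dimethoxybenzoic acid F4. Oxalyl chloride with catalytic DMF in CH2Cl2 should give 3-(benzyloxy)-4,5-dimethoxybenzoyl chloride F5. Adding F5 at 0 °C to methylide 12 (prepared from 11 and KOtBu in THF, used in excess) should give ylide 13 by rapid acylation.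

**Further compounds**

F1 | step 8 | 1-[2,3-dimethoxy-6-(methoxymethoxy)-4-(triisopropylsilyloxy)phenyl]ethanol (racemic) | COCOc1cc(O[Si](C(C)C)(C(C)C)C(C)C)c(OC)c(OC)c1C(C)O
F2 | step 8 | 1-[2,3-dimethoxy-6-(methoxymethoxy)-4-(triisopropylsilyloxy)phenyl]ethanone | COCOc1cc(O[Si](C(C)C)(C(C)C)C(C)C)c(OC)c(OC)c1C(C)=O
F3 | step 8 | 1-[3-(benzyloxy)-4,5-dimethoxyphenyl]-3-[2,3-dimethoxy-6-(methoxymethoxy)-4-(triisopropylsilyloxy)phenyl]propane-1,3-dione | COCOc1cc(O[Si](C(C)C)(C(C)C)C(C)C)c(OC)c(OC)c1C(=O)CC(=O)c1cc(OC)c(OC)c(OCc2ccccc2)c1
F0 | step 4 | none | none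
F4 | step 7 | 3-(benzyloxy)-4,5-dimethoxybenzoic acid | OC(=O)c1cc(OCc2ccccc2)c(OC)c(OC)c1
F5 | step 7 | 3-(benzyloxy)-4,5-dimethoxybenzoyl chloride | ClC(=O)c1cc(OCc2ccccc2)c(OC)c(OC)c1
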